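**Retrosynthetic overview**
1. Target = dauc-7-ene-4β,6α,9α-triol 6-vanillate. Last bonds made: phenol unmasking, C9 ketone reduction, and the C6–O ester bond onto keto diol 19.
2. 19 comes from enedione 17 by a reduction directed by the 4β-hydroxyl; 17 comes from cycloheptadiene 11 by hydroboration of C5=C6 and conversion of the C8 ester carbon into the C8 methyl.
3. Ring B (seven-membered) is built onto ring A by forming C7–C8 and C10–C1 in one operation: diene 6 plus siloxyvinyldiazoacetate 9, by rhodium-carbenoid cyclopropanation and divinylcyclopropane Cope rearrangement (formal [4+3]).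
4. Enabling feature: in ring B, C8–C9–C10 is a three-carbon unit with oxygen on its central carbon C9 (a 2-siloxyvinylcarbene), and C1–C5–C6–C7 is the 1,3-diene of a 1-methyl-2-vinylcyclopentene (ring A) whose terminus C1 becomes the quaternary ring-fusion carbon.
5. Ring A, with the C4 carbinol already in place, comes from (S)-terpinen-4-ol by ozonolysis and aldol ring contraction. Order of ring formation: ring A first, ring B second.

Key step: step 7

Remark on numbering: daucane numbering is used. C1 is the quaternary carbon, C2 and C3 are CH2, C4 is the isopropyl carbinol, C5 is the ring-fusion CH, C6 is the ester carbinol, C7=C8 is the alkene (methyl C14 on C8), C9 is the carbinol and C10 is CH2. Ring A = C1–C5, ring B = C1, C5–C10; β is the face that carries the C1 methyl.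
Assumption: (S)-(+)-terpinen-4-ol of high enantiomeric purity is taken as commercially available; a minor enantiomer would end up as a separable diastereomer after step 7.
Assumption: Rh2(S-PTAD)4 is taken as the catalyst enantiomer that cyclopropanates the vinyl group of 6 on the face leading to 10; the sense of induction is assigned by analogy and has to be confirmed in the first run.

Step 1
Reactants: 1 (S)-(+)-terpinen-4-ol
Product: 2 (S)-triethyl{[4-methyl-1-(propan-2-yl)cyclohex-3-en-1-yl]oxy}silane
Conditions: Et3SiOTf (1.5 equiv), 2,6-lutidine, CH2Cl2, 0 °C to rt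
Reagents that add atoms: triethylsilyl trifluoromethanesulfonate, CC[Si](CC)(CC)OS(=O)(=O)C(F)(F)F
Why: Silyl triflate silylation of a hindered tertiary alcohol (standard protection) leaves the C4 carbinol centre untouched and later prevents O–H insertion in step 7 and retro-aldol or elimination chemistry in step 10.

Step 2
Reactants: 2 (S)-triethyl{[4-methyl-1-(propan-2-yl)cyclohex-3-en-1-yl]oxy}silane
Product: 4 (S)-6-oxo-3-(propan-2-yl)-3-(triethylsilyloxy)heptanal, via secondary ozonide 3 (not isolated)
Conditions: O3, CH2Cl2, −78 °C; then Me2S, −78 °C to rt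
Reagents that add atoms: ozone, [O-][O+]=O
Why: Ozonolysis (Criegee mechanism) of the only C=C bond with reductive work-up should give the 1,6-keto aldehyde without forming or touching a stereocentre.

Step 3
Reactants: 4 (S)-6-oxo-3-(propan-2-yl)-3-(triethylsilyloxy)heptanal
Product: 5 (R)-2-methyl-5-(propan-2-yl)-5-(triethylsilyloxy)cyclopent-1-ene-1-carbaldehyde
Conditions: piperidine (0.3 equiv), AcOH (0.3 equiv), toluene, 80 °C
Reagents that add atoms: none
Why: Amine-catalysed intramolecular aldol condensation (the aldehyde enamine adds to the methyl ketone in a 5-exo closure, then dehydration), the known ring contraction of ozonised p-menth-1-enes to 2-methylcyclopent-1-enecarbaldehydes, should close ring A; the weakly acidic buffer limits β-elimination of the silyloxy group and the quaternary carbinol cannot epimerise.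

Step 4
Reactants: 5 (R)-2-methyl-5-(propan-2-yl)-5-(triethylsilyloxy)cyclopent-1-ene-1-carbaldehyde
Product: 6 (R)-triethyl{[2-ethenyl-3-methyl-1-(propan-2-yl)cyclopent-2-en-1-yl]oxy}silane
Conditions: Ph3PCH3Br, KOtBu, THF, 0 °C to rt
Reagents that add atoms: methyltriphenylphosphonium bromide, C[P+](c1ccccc1)(c1ccccc1)c1ccccc1.[Br-]
Why: Wittig methylenation of the enal with the small unstabilised ylide should give the 1-methyl-2-vinylcyclopentene diene (C1=C5–C6=C7) without touching C4.

Step 5
Reactants: 7 methyl acetoacetate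
Product: 8 methyl 2-diazo-3-oxobutanoate
Conditions: 4-acetamidobenzenesulfonyl azide, Et3N, MeCN, 0 °C to rt
Reagents that add atoms: 4-acetamidobenzenesulfonyl azide, CC(=O)Nc1ccc(cc1)S(=O)(=O)N=[N+]=[N-]
Why: Regitz diazo transfer to the active methylene group of a β-keto ester is a standard, high-yielding reaction.

Step 6
Reactants: 8 methyl 2-diazo-3-oxobutanoate
Product: 9 methyl 3-(tert-butyldimethylsilyloxy)-2-diazobut-3-enoate
Conditions: tBuMe2SiOTf, Et3N, CH2Cl2, 0 °C
Reagents that add atoms: tert-butyldimethylsilyl trifluoromethanesulfonate, CC(C)(C)[Si](C)(C)OS(=O)(=O)C(F)(F)F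
Why: Enol silylation of the acetyl group of a 2-diazo-1,3-dicarbonyl compound with a silyl triflate and an amine base is the standard route to 2-siloxyvinyldiazoacetates.

Step 7
Reactants: 6 (R)-triethyl{[2-ethenyl-3-methyl-1-(propan-2-yl)cyclopent-2-en-1-yl]oxy}silane and 9 methyl 3-(tert-butyldimethylsilyloxy)-2-diazobut-3-enoate
Product: 11 methyl 9-(tert-butyldimethylsilyloxy)-4β-(triethylsilyloxy)dauca-5,8-dien-14-oate, via cis-divinylcyclopropane 10 (not isolated)
Conditions: Rh2(S-PTAD)4 [dirhodium tetrakis((S)-(1-adamantyl)(N-phthalimido)acetate)] (1 mol %), hexanes, slow addition of 9, −20 °C to rt; then toluene, 100 °C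
Reagents that add atoms: none
Why: The catalyst converts 9 into a donor/acceptor rhodium vinylcarbenoid that cyclopropanates the only unhindered alkene of 6, the terminal vinyl group C6=C7 (bond C7–C8 forms here), and the resulting cis-divinylcyclopropane 10 undergoes a Cope ([3,3]-sigmatropic) rearrangement through a boat transition state in which C10–C1 forms and the cyclopropane bond C6–C8 breaks. The closest known reaction type is the tandem cyclopropanation/Cope rearrangement (formal [4+3] cycloaddition) of 2-siloxyvinyldiazoacetates with 1,3-dienes under chiral dirhodium tetracarboxylate catalysis, which is established for 1-vinyl-2-methylcycloalkenes that build an angular-methyl quaternary carbon. The three-membered ring closes by concerted carbenoid [2+1] addition and ring B closes by sigmatropic ring expansion of that cyclopropane, so no direct seven-membered cyclisation is involved. The new quaternary centre C1 is controlled by the catalyst: it fixes the configuration of cyclopropane carbon C6, and the boat geometry transfers it suprafacially so that C10 arrives on the α-face and the methyl ends β, while the cyclopropane centres C6 and C8 become sp2 and vanish. The step needs site selectivity (secured by the hindered, fully substituted ring alkene versus the free vinyl group), the cis-divinyl geometry (secured by the donor/acceptor carbenoid, which places its vinyl group cis to the alkene substituent), facial selectivity against the α-isopropyl group on C4 (catalyst control) and freedom from O–H insertion (secured by the triethylsilyl ether). Heating is included because the C1 methyl is the inward-pointing terminus substituent of the boat and slows the rearrangement.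

Step 8
Reactants: 11 methyl 9-(tert-butyldimethylsilyloxy)-4β-(triethylsilyloxy)dauca-5,8-dien-14-oate
Product: 13 methyl 6α-hydroxy-9-(tert-butyldimethylsilyloxy)-4β-(triethylsilyloxy)dauc-8-en-14-oate, via 6α-alkylborane 12 (not isolated)
Conditions: BH3·THF (3 equiv), THF, 0 °C to rt; then 30% H2O2, aq. NaOAc, 0 °C to rt
Reagents that add atoms: hydrogen peroxide, OO
Why: Hydroboration–oxidation (syn, anti-Markovnikov) should put boron on the CH terminus C6 and hydrogen on C5 from the α-face, opposite the pseudoaxial C1 methyl and the C4 silyloxy group (as in the hydroboration of 5-ene steroids), which sets the trans ring fusion (5α-H) and a 6α-hydroxyl, while the tetrasubstituted push–pull alkene C8=C9 stays inert.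

Step 9
Reactants: 13 methyl 6α-hydroxy-9-(tert-butyldimethylsilyloxy)-4β-(triethylsilyloxy)dauc-8-en-14-oate
Product: 15 6α-hydroxy-4β-(triethylsilyloxy)dauc-8(14)-en-9-one, via allylic alcohol 14 (not isolated)
Conditions: iBu2AlH (4 equiv), CH2Cl2, −78 °C; aq. KNaC4H4O6; then oxalic acid (0.1 equiv), wet CH2Cl2, 0 °C
Reagents that add atoms: none
Why: Hydride reduction of the vinylogous carbonate ester to the 2-siloxy allylic alcohol, followed by acid-induced ionisation and desilylation (β-alkoxy enoate to α-methylene ketone unmasking of the Stork–Danheiser type), turns the ester carbon into the future C8 methyl carbon and unveils the C9 ketone without affecting a stereocentre; closure of the 6-hydroxyl onto the enone would be a disfavoured 5-endo process.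

Step 10
Reactants: 15 6α-hydroxy-4β-(triethylsilyloxy)dauc-8(14)-en-9-one
Product: 17 4β-(triethylsilyloxy)dauc-7-ene-6,9-dione, via methylene diketone 16 (not isolated)
Conditions: Dess–Martin periodinane, CH2Cl2, rt; then Et3N, rt
Reagents that add atoms: none
Why: Dess–Martin oxidation of the C6 alcohol gives a 1,4-diketone whose C7 hydrogens are both α to C6=O and allylic, so amine-mediated enolisation and γ-protonation should move the exocyclic alkene into the ring to give the conjugated enedione (alkene isomerisation into conjugation), while the hindered C5–H is not exchanged under these mild conditions.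

Step 11
Reactants: 17 4β-(triethylsilyloxy)dauc-7-ene-6,9-dione
Product: 18 4β-hydroxydauc-7-ene-6,9-dione
Conditions: HF·pyridine, pyridine, THF, 0 °C to rt
Reagents that add atoms: none
Why: Fluoride cleavage of the tertiary triethylsilyl ether under buffered acidic conditions (silyl ether deprotection) is chosen so that the resulting β-hydroxy ketone sees no base that could trigger retro-aldol cleavage or β-elimination.

Step 12
Reactants: 18 4β-hydroxydauc-7-ene-6,9-dione
Product: 19 4β,6α-dihydroxydauc-7-en-9-one
Conditions: Me4NBH(OAc)3, MeCN/AcOH (1:1), −25 °C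
Reagents that add atoms: none
Why: Evans–Saksena hydroxyl-directed reduction: the borohydride exchanges onto the 4β-hydroxyl and should deliver hydride intramolecularly to the β-face of the C6 carbonyl through a six-membered transition state, giving the 6α-alcohol (1,3-anti diol), while the C9 carbonyl, which has no directing hydroxyl, is left alone.

Step 13
Reactants: 20 vanillic acid
Product: 22 4-(tert-butyldimethylsilyloxy)-3-methoxybenzoic acid, via silyl ester 21 (not isolated)
Conditions: tBuMe2SiCl (2.3 equiv), imidazole, DMF, rt; then AcOH/THF/H2O, rt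
Reagents that add atoms: tert-butyldimethylsilyl chloride, CC(C)(C)[Si](C)(C)Cl
Why: Exhaustive silylation followed by selective hydrolysis of the labile silyl ester (standard phenol protection) should leave the phenol as its silyl ether and the acid free.

Step 14
Reactants: 19 4β,6α-dihydroxydauc-7-en-9-one and 22 4-(tert-butyldimethylsilyloxy)-3-methoxybenzoic acid
Product: 24 4β-hydroxy-9-oxodauc-7-en-6α-yl 4-(tert-butyldimethylsilyloxy)-3-methoxybenzoate, via mixed anhydride 23 (not isolated)
Conditions: 2,4,6-Cl3C6H2COCl, Et3N, THF, rt; then 19, DMAP, toluene, rt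
Reagents that add atoms: none
Why: Yamaguchi esterification through the mixed anhydride should acylate the secondary allylic 6α-hydroxyl only, the tertiary 4β-hydroxyl being unreactive, and no stereocentre is touched.

Step 15
Reactants: 24 4β-hydroxy-9-oxodauc-7-en-6α-yl 4-(tert-butyldimethylsilyloxy)-3-methoxybenzoate
Product: 25 4β,9α-dihydroxydauc-7-en-6α-yl 4-(tert-butyldimethylsilyloxy)-3-methoxybenzoate
Conditions: (R)-2-methyl-CBS-oxazaborolidine (1.5 equiv), BH3·SMe2, THF, −40 °C; MeOH quench
Reagents that add atoms: none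
Why: Corey–Bakshi–Shibata reduction: with the α-methyl alkenyl group as the large and C10H2 as the small substituent, the (R)-oxazaborolidine–borane complex should deliver hydride to the β-face of the C9 carbonyl and give the 9α (S) allylic alcohol under reagent control, against the substrate preference for attack anti to the C1 methyl; 1,2-selectivity is inherent to the reagent and the aryl ester is not reduced at this temperature.

Step 16
Reactants: 25 4β,9α-dihydroxydauc-7-en-6α-yl 4-(tert-butyldimethylsilyloxy)-3-methoxybenzoate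
Product: 26 4β,9α-dihydroxydauc-7-en-6α-yl 4-hydroxy-3-methoxybenzoate (target CNP0189996.2)
Conditions: Bu4NF, AcOH (1:1), THF, 0 °C
Reagents that add atoms: none
Why: Fluoride cleavage of the aryl silyl ether buffered with acetic acid (silyl ether deprotection) should free the phenol without acyl migration or ester cleavage.

**Compound list**
1 | (S)-(+)-terpinen-4-ol, (S)-4-methyl-1-(propan-2-yl)cyclohex-3-en-1-ol | CC1=CC[C@](O)(C(C)C)CC1 | starting material
2 | (S)-triethyl{[4-methyl-1-(propan-2-yl)cyclohex-3-en-1-yl]oxy}silane | CC1=CC[C@](O[Si](CC)(CC)CC)(C(C)C)CC1 | intermediate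
3 | secondary ozonide of 2 (1,2,4-trioxolane across the former C=C; the two acetal carbons unassigned; not isolated) | CC12CC[C@@](O[Si](CC)(CC)CC)(C(C)C)CC(OO1)O2 | intermediate
4 | (S)-6-oxo-3-(propan-2-yl)-3-(triethylsilyloxy)heptanal | CC(=O)CC[C@@](O[Si](CC)(CC)CC)(C(C)C)CC=O | intermediate
5 | (R)-2-methyl-5-(propan-2-yl)-5-(triethylsilyloxy)cyclopent-1-ene-1-carbaldehyde | O=CC1=C(C)CC[C@@]1(O[Si](CC)(CC)CC)C(C)C | intermediate
6 | (R)-triethyl{[2-ethenyl-3-methyl-1-(propan-2-yl)cyclopent-2-en-1-yl]oxy}silane | C=CC1=C(C)CC[C@@]1(O[Si](CC)(CC)CC)C(C)C | intermediate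
7 | methyl acetoacetate | CC(=O)CC(=O)OC | starting material
8 | methyl 2-diazo-3-oxobutanoate | CC(=O)C(=[N+]=[N-])C(=O)OC | intermediate
9 | methyl 3-(tert-butyldimethylsilyloxy)-2-diazobut-3-enoate | C=C(O[Si](C)(C)C(C)(C)C)C(=[N+]=[N-])C(=O)OC | intermediate
10 | methyl 1-[1-(tert-butyldimethylsilyloxy)ethenyl]-2-[(R)-2-methyl-5-(propan-2-yl)-5-(triethylsilyloxy)cyclopent-1-en-1-yl]cyclopropane-1-carboxylate, the two alkenyl groups cis (not isolated) | COC(=O)[C@]1(C(=C)O[Si](C)(C)C(C)(C)C)C[C@H]1C1=C(C)CC[C@@]1(O[Si](CC)(CC)CC)C(C)C | intermediate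
11 | methyl 9-(tert-butyldimethylsilyloxy)-4β-(triethylsilyloxy)dauca-5,8-dien-14-oate (1β-methyl) | COC(=O)C1=C(O[Si](C)(C)C(C)(C)C)C[C@@]2(C)CC[C@@](O[Si](CC)(CC)CC)(C(C)C)C2=CC1 | intermediate
12 | 6α-boryl adduct of 11 (5α-H; drawn as the monoalkylborane; not isolated) | B[C@H]1CC(C(=O)OC)=C(O[Si](C)(C)C(C)(C)C)C[C@@]2(C)CC[C@@](O[Si](CC)(CC)CC)(C(C)C)[C@H]12 | intermediate
13 | methyl 6α-hydroxy-9-(tert-butyldimethylsilyloxy)-4β-(triethylsilyloxy)dauc-8-en-14-oate (5α-H) | O[C@H]1CC(C(=O)OC)=C(O[Si](C)(C)C(C)(C)C)C[C@@]2(C)CC[C@@](O[Si](CC)(CC)CC)(C(C)C)[C@H]12 | intermediate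
14 | 9-(tert-butyldimethylsilyloxy)-4β-(triethylsilyloxy)dauc-8-ene-6α,14-diol (not isolated) | O[C@H]1CC(CO)=C(O[Si](C)(C)C(C)(C)C)C[C@@]2(C)CC[C@@](O[Si](CC)(CC)CC)(C(C)C)[C@H]12 | intermediate
15 | 6α-hydroxy-4β-(triethylsilyloxy)dauc-8(14)-en-9-one | O[C@H]1CC(=C)C(=O)C[C@@]2(C)CC[C@@](O[Si](CC)(CC)CC)(C(C)C)[C@H]12 | intermediate
16 | 4β-(triethylsilyloxy)dauc-8(14)-ene-6,9-dione (not isolated) | O=C1CC(=C)C(=O)C[C@@]2(C)CC[C@@](O[Si](CC)(CC)CC)(C(C)C)[C@H]12 | intermediate
17 | 4β-(triethylsilyloxy)dauc-7-ene-6,9-dione (5α-H, trans-fused) | O=C1C=C(C)C(=O)C[C@@]2(C)CC[C@@](O[Si](CC)(CC)CC)(C(C)C)[C@H]12 | intermediate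
18 | 4β-hydroxydauc-7-ene-6,9-dione | O=C1C=C(C)C(=O)C[C@@]2(C)CC[C@@](O)(C(C)C)[C@H]12 | intermediate
19 | 4β,6α-dihydroxydauc-7-en-9-one | O[C@H]1C=C(C)C(=O)C[C@@]2(C)CC[C@@](O)(C(C)C)[C@H]12 | intermediate
20 | vanillic acid (4-hydroxy-3-methoxybenzoic acid) | COc1cc(C(=O)O)ccc1O | starting material
21 | tert-butyldimethylsilyl 4-(tert-butyldimethylsilyloxy)-3-methoxybenzoate (not isolated) | COc1cc(C(=O)O[Si](C)(C)C(C)(C)C)ccc1O[Si](C)(C)C(C)(C)C | intermediate
22 | 4-(tert-butyldimethylsilyloxy)-3-methoxybenzoic acid | COc1cc(C(=O)O)ccc1O[Si](C)(C)C(C)(C)C | intermediate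
23 | 4-(tert-butyldimethylsilyloxy)-3-methoxybenzoic 2,4,6-trichlorobenzoic anhydride (not isolated) | COc1cc(C(=O)OC(=O)c2c(Cl)cc(Cl)cc2Cl)ccc1O[Si](C)(C)C(C)(C)C | intermediate
24 | 4β-hydroxy-9-oxodauc-7-en-6α-yl 4-(tert-butyldimethylsilyloxy)-3-methoxybenzoate | COc1cc(C(=O)O[C@H]2C=C(C)C(=O)C[C@@]3(C)CC[C@@](O)(C(C)C)[C@H]23)ccc1O[Si](C)(C)C(C)(C)C | intermediate
25 | 4β,9α-dihydroxydauc-7-en-6α-yl 4-(tert-butyldimethylsilyloxy)-3-methoxybenzoate | COc1cc(C(=O)O[C@H]2C=C(C)[C@@H](O)C[C@@]3(C)CC[C@@](O)(C(C)C)[C@H]23)ccc1O[Si](C)(C)C(C)(C)C | intermediate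
26 | 4β,9α-dihydroxydauc-7-en-6α-yl 4-hydroxy-3-methoxybenzoate (CNP0189996.2) | COc1cc(C(=O)O[C@H]2C=C(C)[C@@H](O)C[C@@]3(C)CC[C@@](O)(C(C)C)[C@H]23)ccc1O | target

**Step count and risks**
Total step count: 16 (steps 5, 6 and 13 make the two side fragments).
Longest linear sequence: 13 steps (1, 2, 3, 4, 7, 8, 9, 10, 11, 12, 14, 15, 16).

Steps most likely to fail:

Step 7. The catalyst has to override the C4 substituents (the α-isopropyl group lies on the face where C10 must arrive), so mismatched double stereodifferentiation could erode the facial selectivity of the cyclopropanation. The sigmatropic step could also stall at the hindered, methyl-bearing terminus and let cyclopropane isomerisation or C–H insertion take over. The fallback sets out from diene 6 and returns at enedione 17. Diene 6 is combined in a [4+3] cycloaddition with the oxyallyl cation generated from 3-chlorobutan-2-one (Et3N, CF3CH2OH), giving 4β-(triethylsilyloxy)dauc-5-en-9-one F1, which already carries the C8 methyl; the facial selectivity at C1 would then rest on the C4 substituents, and the C1 epimers would be separated here. BH3·THF reduces the ketone and hydroborates C5=C6 to the borane adduct F2, and oxidative work-up (H2O2, NaOAc) gives 4β-(triethylsilyloxy)daucane-6α,9-diol F3. Dess–Martin oxidation gives 4β-(triethylsilyloxy)daucane-6,9-dione F4, and dehydrogenation between C7 and C8 with 2-iodoxybenzoic acid (DMSO, 70 °C), the only position with hydrogens on both carbons between the carbonyls, gives 17.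

Step 8. Borane could add from the β-face, because the α-face is the concave face of the cyclohepta-1,4-diene and also carries the C4 isopropyl group; this would give the cis ring fusion. The fallback sets out from 11 and returns at 17; it replaces kinetic face control by thermodynamic control at C5. The β-face adduct series is carried through the conditions of steps 8 to 10: 6β-alkylborane F5, cis-fused alcohol F6, allylic alcohol F7, cis-fused methylene ketone F8, cis-fused methylene diketone F9 and cis-fused enedione F10. F10 is then equilibrated at C5 through the C6 enol with DBU (toluene, rt), which should favour the trans-fused 17 because C6 is then cis to the silyloxy group and no longer to the α-isopropyl group on C4; loss of the β-silyloxy group is the side reaction to watch. Since C6 is a ketone at this stage, its configuration is set afresh in step 12.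

Step 15. Substrate-controlled hydride delivery from the α-face (anti to the C1 methyl) could override the reagent and give the 9β-alcohol. The fallback sets out from 24 and returns at 25; it accepts the substrate preference and inverts. Luche reduction (NaBH4, CeCl3·7H2O, MeOH, −78 °C) gives the 9β-alcohol F11. Mitsunobu inversion with chloroacetic acid (PPh3, diisopropyl azodicarboxylate, toluene), in which the nucleophile enters from the open α-face, gives the 9α-chloroacetate F12. Selective removal of the chloroacetyl group with thiourea (2,6-lutidine, EtOH, 40 °C) leaves the vanillate untouched and gives 25.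

Further compounds
F1 | step 7 | 4β-(triethylsilyloxy)dauc-5-en-9-one (C8 epimers) | CC1C(=O)C[C@@]2(C)CC[C@@](O[Si](CC)(CC)CC)(C(C)C)C2=CC1
F2 | step 7 | borane adduct of F1 (6α-boryl, 9-boryloxy, 5α-H) | B[C@H]1CC(C)C(OB)C[C@@]2(C)CC[C@@](O[Si](CC)(CC)CC)(C(C)C)[C@H]12
F3 | step 7 | 4β-(triethylsilyloxy)daucane-6α,9-diol (C8 and C9 epimers) | O[C@H]1CC(C)C(O)C[C@@]2(C)CC[C@@](O[Si](CC)(CC)CC)(C(C)C)[C@H]12
F4 | step 7 | 4β-(triethylsilyloxy)daucane-6,9-dione (C8 epimers) | O=C1CC(C)C(=O)C[C@@]2(C)CC[C@@](O[Si](CC)(CC)CC)(C(C)C)[C@H]12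
F5 | step 8 | 6β-boryl adduct of 11 (5β-H) | B[C@@H]1CC(C(=O)OC)=C(O[Si](C)(C)C(C)(C)C)C[C@@]2(C)CC[C@@](O[Si](CC)(CC)CC)(C(C)C)[C@@H]12
F6 | step 8 | methyl 6β-hydroxy-9-(tert-butyldimethylsilyloxy)-4β-(triethylsilyloxy)-5β-dauc-8-en-14-oate | O[C@@H]1CC(C(=O)OC)=C(O[Si](C)(C)C(C)(C)C)C[C@@]2(C)CC[C@@](O[Si](CC)(CC)CC)(C(C)C)[C@@H]12
F7 | step 8 | 9-(tert-butyldimethylsilyloxy)-4β-(triethylsilyloxy)-5β-dauc-8-ene-6β,14-diol | O[C@@H]1CC(CO)=C(O[Si](C)(C)C(C)(C)C)C[C@@]2(C)CC[C@@](O[Si](CC)(CC)CC)(C(C)C)[C@@H]12
F8 | step 8 | 6β-hydroxy-4β-(triethylsilyloxy)-5β-dauc-8(14)-en-9-one | O[C@@H]1CC(=C)C(=O)C[C@@]2(C)CC[C@@](O[Si](CC)(CC)CC)(C(C)C)[C@@H]12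
F9 | step 8 | 4β-(triethylsilyloxy)-5β-dauc-8(14)-ene-6,9-dione | O=C1CC(=C)C(=O)C[C@@]2(C)CC[C@@](O[Si](CC)(CC)CC)(C(C)C)[C@@H]12
F10 | step 8 | 4β-(triethylsilyloxy)-5β-dauc-7-ene-6,9-dione (cis-fused) | O=C1C=C(C)C(=O)C[C@@]2(C)CC[C@@](O[Si](CC)(CC)CC)(C(C)C)[C@@H]12
F11 | step 15 | 4β,9β-dihydroxydauc-7-en-6α-yl 4-(tert-butyldimethylsilyloxy)-3-methoxybenzoate | COc1cc(C(=O)O[C@H]2C=C(C)[C@H](O)C[C@@]3(C)CC[C@@](O)(C(C)C)[C@H]23)ccc1O[Si](C)(C)C(C)(C)C
F12 | step 15 | 9α-(chloroacetoxy)-4β-hydroxydauc-7-en-6α-yl 4-(tert-butyldimethylsilyloxy)-3-methoxybenzoate | COc1cc(C(=O)O[C@H]2C=C(C)[C@@H](OC(=O)CCl)C[C@@]3(C)CC[C@@](O)(C(C)C)[C@H]23)ccc1O[Si](C)(C)C(C)(C)C
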